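**Route in one sentence:** a chiral phosphoric acid lets 2-methylpropanoic acid open one of the two enantiotopic CH2–O bonds of the achiral oxetanol 5, which makes one ester, frees the other arm as an alcohol and sets the carbinol stereocenter in the same step.

## Structural features

The target is a thymol-type monoterpenoid with a single ring, a benzene ring (C1'–C6') carrying a free phenol at C2', a methyl group at C4' and, at C1', an open chain C1–C2–C3. C2 is a fully substituted benzylic carbinol (aryl, free tertiary OH, two CH2O groups); O1 is esterified with (2S)-2-methylbutanoic acid and O3 with 2-methylpropanoic acid. There are two stereocenters, C2 (S) and the α-carbon of the 2-methylbutanoate (S); they are four bonds apart, so neither can control the other, and the second one can be bought. C2 is stereogenic only because its two CH2O arms carry acyl groups that differ by one methylene at the far end, so no reagent acting at C2 on a compound with both esters in place can tell the arms apart. The fragile features are the esters, the ortho phenol and the tertiary alcohol: any acyl shift (O1 to O3 in a monoester, or through O2 in the diester) exchanges the arms and inverts C2 without breaking a bond at C2, the phenol is a 5-exo nucleophile toward C1 or C3 and an acyl acceptor, and the tertiary benzylic alcohol on an electron-rich ring can ionise. The real difficulty is therefore to distinguish two enantiotopic CH2–O groups on a quaternary carbinol, put one specific acyl group on each, and never pass through conditions that shuffle acyl groups. The key step exploits the fact that the unit O1–C1–C2(OH)(Ar)–C3–O3 is an opened 3-aryloxetan-3-ol: in the closed four-membered ring one oxygen bridges C1 and C3 only, the two CH2–O bonds are enantiotopic, and cleaving one with a carboxylic acid gives one ester and one free alcohol at once.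

## Logic of the disconnections

**10 ⇒ 9.** The phenolic O–H is traced back to an O–CH2Ph bond. A free phenol ortho to C2 would attack an activated ring CH2 in a 5-exo manner and would compete for acyl groups. The benzyl ether can be removed under neutral, aprotic conditions. The gain is chemoselectivity in every earlier step; the demand is a last step that cannot trigger an acyl shift.

**9 ⇒ 7 + 8.** The acyl C–O bond of the 2-methylbutanoate at O1 is cut. In 7 this oxygen is the only unhindered hydroxyl (phenol masked, O2 tertiary), and the second stereocenter arrives ready-made in 8. The demand is a fast acylation at low temperature, so that the degenerate 1,3-shift of the acyl group already present in 7 cannot compete.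

**7 ⇒ 5 + 6 (key).** The alkyl O3–C3 bond of the 2-methylpropanoate is cut, not its acyl C–O bond, and C3 is reconnected to O1 to close the four-membered ring. The problem of telling two near-identical esters apart becomes the choice between two enantiotopic ring C–O bonds. The ester and the free alcohol for the next step appear together, no protecting group is needed on either arm, and the ring can open only once and only at CH2. The gain is the step from a chiral, differentiated chain to an achiral, mirror-symmetric precursor without a stereocenter. The demand is catalyst-controlled selection of one CH2 under acid mild enough to leave the C2–OH bond and the new ester in place.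

**5 ⇒ 2 + 3 (through 4).** The aryl–carbinol bond C1'–C2, the most hindered bond of the target, is cut as a carbonyl addition. 3 delivers C1, C2, C3 and the bridging oxygen at the correct oxidation level in one commercial piece. The demand is a regiodefined aryl anion and a low temperature.

**2 ⇒ 1.** The O–benzyl bond is cut. 1 already carries bromine ortho to the hydroxyl and para to the methyl group, which is the full substitution pattern of the ring.

## Other disconnections considered

**Alternative 1:** (the first that comes to mind) C2–O2 and C1–O1 are cut together as the two C–O bonds of an alkene dihydroxylation. From 2, the allylic alcohol A1 (2-[2-(benzyloxy)-4-methylphenyl]prop-2-en-1-ol) would be made and esterified to its 2-methylpropanoate A2. Sharpless asymmetric dihydroxylation of A2 (K2OsO2(OH)4, (DHQD)2PHAL, K3Fe(CN)6, K2CO3, aqueous t-BuOH) would give 7, which would then follow steps 4 and 5. The chosen plan is preferred on three grounds: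
- The standard medium is aqueous carbonate at about pH 12. Under it 7, whose configuration rests only on the position of one acyl group, is exposed to the degenerate 1,3-acyl shift and to hydrolysis.
- The alkene is 1,1-disubstituted with an ortho-substituted aryl group twisted out of conjugation, a class for which facial discrimination is less secure.
- A1 needs two or three steps from 2, so the route is longer.

**Alternative 2:** the C1'–C2 bond is cut with the unprotected phenol as nucleophile. An ortho-selective asymmetric Friedel–Crafts hydroxyalkylation of 3-methylphenol A3 with the ketoester A4 (ethyl 3-(benzyloxy)-2-oxopropanoate) on a chiral titanium BINOLate (from Ti(OiPr)4 and BINOL) would give the hydroxy ester A5 (ethyl (2S)-3-(benzyloxy)-2-hydroxy-2-(2-hydroxy-4-methylphenyl)propanoate). This is convergent and sets C2 while the arms differ (ester versus benzyl ether). The chosen plan is preferred on three grounds: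
- A3 has three nucleophilic positions (C2, C4, C6), so regiocontrol rests entirely on a metal phenoxide template.
- Enantiofacial control on a non-fluorinated, enolisable ketoester is uncertain.
- A5 still needs an ester reduction, masking of the phenol and two acylations separated by a debenzylation, at least eight steps in all. In the chosen plan both arms come from 3 at the right oxidation level.

**Alternative 3:** the same alkyl C3–O3 bond is cut as in the chosen plan, but from an epoxide. Sharpless asymmetric epoxidation of A1 (Ti(OiPr)4, diethyl tartrate, t-BuOOH) would give the epoxy alcohol A6. Acylation with 8 would give the glycidyl ester A7, and opening at the epoxide CH2 with a carboxylate salt of 6 would give 9. The chosen plan is preferred on three grounds: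
- In A6 and A7 the ring oxygen sits on the benzylic carbon C2 of an electron-rich arene, so acid or Lewis acid activation favours opening at C2 and not at CH2.
- The ester carbonyl of A7 can attack the epoxide CH2 internally to give a six-membered dioxanylium ion with a mirror plane, which erases the stereocenter.
- The stereocenter needs a separate asymmetric step and the sequence is seven to eight steps. In 5 the ring oxygen is bonded to C1 and C3 only, so neither failure mode exists.

Key step: step 3

Assumption: 1, 3, 6 and 8 are taken as commercial. The absolute sense of induction in step 3 cannot be predicted with confidence, so (R)-TRIP is written and its commercial antipode is used instead if the first run shows that the other CH2 group is opened.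

## Steps

Step 1
Reactants: 1 2-bromo-5-methylphenol
Product: 2 2-(benzyloxy)-1-bromo-4-methylbenzene
Conditions: BnBr, K2CO3, DMF, 25 °C
Reagents that add atoms: benzyl bromide, BrCc1ccccc1
Why: Williamson ether synthesis: K2CO3 deprotonates the phenol and the phenoxide displaces bromide from benzyl bromide (SN2); no stereocenter is involved and the aryl bromide is inert.

Step 2
Reactants: 2 2-(benzyloxy)-1-bromo-4-methylbenzene; 3 oxetan-3-one
Product: 5 3-[2-(benzyloxy)-4-methylphenyl]oxetan-3-ol, via aryllithium 4 (not isolated)
Conditions: n-BuLi, THF, −78 °C; then 3, −78 to 0 °C; aq. NH4Cl
Reagents that add atoms: none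
Why: Bromine–lithium exchange followed by 1,2-addition of the aryllithium 4 to the strained, strongly electrophilic carbonyl group of 3; at −78 °C enolisation of 3 and proton transfer from the benzylic CH2 of 4 (which would lead to a Wittig rearrangement) should be slow. The product 5 has a mirror plane through C3, its aryl and hydroxyl groups and the ring oxygen, so no stereocenter is formed.

Step 3
Reactants: 5 3-[2-(benzyloxy)-4-methylphenyl]oxetan-3-ol; 6 2-methylpropanoic acid
Product: 7 (2R)-2-[2-(benzyloxy)-4-methylphenyl]-2,3-dihydroxypropyl 2-methylpropanoate
Conditions: 6 (3 equiv), (R)-TRIP [(R)-3,3'-bis(2,4,6-triisopropylphenyl)-1,1'-binaphthyl-2,2'-diyl hydrogen phosphate] (10 mol%), dry toluene, 40 °C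
Reagents that add atoms: none
Why: Proposed new method: the phosphoric acid and 6 are expected to form a hydrogen-bonded heterodimer in which the P–OH proton activates the ring oxygen of 5 while the phosphoryl oxygen holds the carboxylic O–H, so that the carbonyl oxygen of 6 attacks one ring CH2 from the rear (SN2) and the ring oxygen leaves as the hydroxyl group of the other arm; the closest known reaction types are the chiral-phosphoric-acid-catalysed desymmetrising openings of 3-substituted and 3,3-disubstituted oxetanes by thiols and by chloride, and the opening of meso-epoxides by carboxylic acids under the same heterodimer activation. No ring is closed: a four-membered ring is opened with release of its strain (about 25 kcal/mol), and since the ring oxygen of 5 is bonded to the two CH2 carbons only, every opening must take place at CH2 and leaves the C–O bond of the carbinol untouched. The one new stereocenter (C2 of 7, the former C3 of the ring) arises from the choice between two enantiotopic CH2–O bonds and is therefore under catalyst control alone: the tertiary hydroxyl can add a further hydrogen bond to the phosphate, the bulky 2-(benzyloxy)-4-methylphenyl group has to point away from the 2,4,6-triisopropylphenyl walls, and this fixed orientation places only one CH2 under the bound acid. Mono-functionalisation is built in, because the ring can open only once and the second arm appears as the free alcohol. Chemoselectivity over ionisation at C3 is expected because a phosphoric acid in toluene is too weak to form the strained oxetanyl cation, the excess of 6 outcompetes the hydroxyl groups of 5 and 7 as nucleophiles, and the benzyl ether keeps the phenol oxygen from a 5-exo attack on the ring. The background reaction should be negligible, as 6 alone does not activate an oxetane at 40 °C. The sense of induction has to be assigned on the first run, and the antipodal catalyst is used if the other CH2 group is opened.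

Step 4
Reactants: 7 (2R)-2-[2-(benzyloxy)-4-methylphenyl]-2,3-dihydroxypropyl 2-methylpropanoate; 8 (2S)-2-methylbutanoic anhydride
Product: 9 (2S)-2-[2-(benzyloxy)-4-methylphenyl]-2-hydroxy-3-[(2-methylpropanoyl)oxy]propyl (2S)-2-methylbutanoate
Conditions: 8, pyridine, DMAP (5 mol%), CH2Cl2, −20 to 0 °C
Reagents that add atoms: none
Why: DMAP-catalysed acylation (nucleophilic catalysis through the N-acylpyridinium ion) of the only unhindered hydroxyl group; the tertiary benzylic alcohol should not react at this temperature and the phenol is masked. The configuration at C2 should be kept because acylation at −20 °C is faster than the 1,3-shift of the 2-methylpropanoyl group, and the α-stereocenter comes unchanged from 8, since pyridine at low temperature should not enolise the acylpyridinium ion.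

Step 5
Reactants: 9 (2S)-2-[2-(benzyloxy)-4-methylphenyl]-2-hydroxy-3-[(2-methylpropanoyl)oxy]propyl (2S)-2-methylbutanoate
Product: 10 (2S)-2-hydroxy-2-(2-hydroxy-4-methylphenyl)-3-[(2-methylpropanoyl)oxy]propyl (2S)-2-methylbutanoate
Conditions: H2 (1 atm), Pd/C (10%), EtOAc, 25 °C
Reagents that add atoms: none
Why: Hydrogenolysis of the aryl benzyl ether on palladium; the medium is neutral and aprotic, so neither ester should migrate or be transesterified, and the tertiary benzylic C–OH bond, which needs acid for hydrogenolysis, is kept. Both stereocenters are untouched.

## Compound list

1 | 2-bromo-5-methylphenol | Cc1ccc(Br)c(O)c1 | starting material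
2 | 2-(benzyloxy)-1-bromo-4-methylbenzene | Cc1ccc(Br)c(OCc2ccccc2)c1 | intermediate
3 | oxetan-3-one | O=C1COC1 | starting material
4 | [2-(benzyloxy)-4-methylphenyl]lithium | [Li]c1ccc(C)cc1OCc1ccccc1 | intermediate
5 | 3-[2-(benzyloxy)-4-methylphenyl]oxetan-3-ol | OC1(COC1)c1ccc(C)cc1OCc1ccccc1 | intermediate
6 | 2-methylpropanoic acid | CC(C)C(O)=O | starting material
7 | (2R)-2-[2-(benzyloxy)-4-methylphenyl]-2,3-dihydroxypropyl 2-methylpropanoate | OC[C@@](O)(COC(=O)C(C)C)c1ccc(C)cc1OCc1ccccc1 | intermediate
8 | (2S)-2-methylbutanoic anhydride | CC[C@H](C)C(=O)OC(=O)[C@@H](C)CC | starting material
9 | (2S)-2-[2-(benzyloxy)-4-methylphenyl]-2-hydroxy-3-[(2-methylpropanoyl)oxy]propyl (2S)-2-methylbutanoate | CC[C@H](C)C(=O)OC[C@@](O)(COC(=O)C(C)C)c1ccc(C)cc1OCc1ccccc1 | intermediate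
10 | (2S)-2-hydroxy-2-(2-hydroxy-4-methylphenyl)-3-[(2-methylpropanoyl)oxy]propyl (2S)-2-methylbutanoate | CC[C@H](C)C(=O)OC[C@@](O)(COC(=O)C(C)C)c1ccc(C)cc1O | target

## Step count and least certain steps

Total step count: 5. Longest linear sequence: 5 steps (from 1; 3, 6 and 8 enter at steps 2, 3 and 4).

**Step 3 (key step, proposed new method).**
- What may go wrong: a carboxylic acid is a weaker nucleophile than the thiols and chloride of the known oxetane openings, so the ring may open too slowly. Forcing it (stronger acid, higher temperature) invites poor discrimination between the two enantiotopic CH2 groups, alkylation of the phosphate by the ring (loss of catalyst), substitution at C3 through the benzylic cation, acid-catalysed 1,3-shift of the new acyl group (racemisation at C2), and ether formation with the liberated primary alcohol.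
- Fallback (known chemistry): it sets out from 5 and comes back at 7. Acid-catalysed hydration of the oxetane (dilute H2SO4, aqueous THF) would give the prochiral triol 2-[2-(benzyloxy)-4-methylphenyl]propane-1,2,3-triol F1. A lipase-catalysed enantioselective mono-acylation of F1 (Candida antarctica lipase B or Burkholderia cepacia lipase, 2-methylpropanoic anhydride, t-BuOMe, 25 °C) would then give 7. The enzyme is selected for the arm preference that gives 7, and conversion is held below the point of double acylation.

**Step 4.**
- What may go wrong: the α-branched anhydride may acylate slowly, so that base-induced 1,3-shift of the 2-methylpropanoyl group in 7 (inversion at C2) or enolisation of the activated chiral acyl group (loss of its α-configuration) competes.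
- Fallback: it sets out from 5 and comes back at 9 by reversing the order in which the two acyl groups arrive. The key reaction would be run with (2S)-2-methylbutanoic acid and the antipodal catalyst (S)-TRIP, so that the other CH2 is opened and the chiral acid is never activated as an acyl donor. This would give (2S)-2-[2-(benzyloxy)-4-methylphenyl]-2,3-dihydroxypropyl (2S)-2-methylbutanoate F2. Its primary alcohol would then be acylated with an excess of the unhindered, achiral 2-methylpropanoic anhydride (pyridine, DMAP, CH2Cl2, −20 °C) to give 9.

**Step 2.**
- What may go wrong: 4 may act as a base toward 3 (enolisation), or the aryl anion may move to the benzylic CH2 of its own benzyl ether and rearrange before it adds.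
- Fallback: it sets out from 2 and comes back at 7, giving up the oxetane. 4, made as before, would be added to the less strained ketone 2,2-dimethyl-1,3-dioxan-5-one to give 5-[2-(benzyloxy)-4-methylphenyl]-2,2-dimethyl-1,3-dioxan-5-ol F3. Hydrolysis of its acetal (aqueous acetic acid) would give the triol F1 of the fallback to step 3, and the lipase-catalysed mono-acylation described there would lead to 7.

## Further compounds

F1 | step 3 | 2-[2-(benzyloxy)-4-methylphenyl]propane-1,2,3-triol | OCC(O)(CO)c1ccc(C)cc1OCc1ccccc1
F2 | step 4 | (2S)-2-[2-(benzyloxy)-4-methylphenyl]-2,3-dihydroxypropyl (2S)-2-methylbutanoate | CC[C@H](C)C(=O)OC[C@@](O)(CO)c1ccc(C)cc1OCc1ccccc1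
F3 | step 2 | 5-[2-(benzyloxy)-4-methylphenyl]-2,2-dimethyl-1,3-dioxan-5-ol | CC1(C)OCC(O)(CO1)c1ccc(C)cc1OCc1ccccc1
A1 | alternative 1 | 2-[2-(benzyloxy)-4-methylphenyl]prop-2-en-1-ol | C=C(CO)c1ccc(C)cc1OCc1ccccc1
A2 | alternative 1 | 2-[2-(benzyloxy)-4-methylphenyl]prop-2-en-1-yl 2-methylpropanoate | C=C(COC(=O)C(C)C)c1ccc(C)cc1OCc1ccccc1
A3 | alternative 2 | 3-methylphenol | Cc1cccc(O)c1
A4 | alternative 2 | ethyl 3-(benzyloxy)-2-oxopropanoate | CCOC(=O)C(=O)COCc1ccccc1
A5 | alternative 2 | ethyl (2S)-3-(benzyloxy)-2-hydroxy-2-(2-hydroxy-4-methylphenyl)propanoate | CCOC(=O)[C@@](O)(COCc1ccccc1)c1ccc(C)cc1O
A6 | alternative 3 | {(2R)-2-[2-(benzyloxy)-4-methylphenyl]oxiran-2-yl}methanol | OC[C@@]1(CO1)c1ccc(C)cc1OCc1ccccc1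
A7 | alternative 3 | {(2S)-2-[2-(benzyloxy)-4-methylphenyl]oxiran-2-yl}methyl (2S)-2-methylbutanoate | CC[C@H](C)C(=O)OC[C@@]1(CO1)c1ccc(C)cc1OCc1ccccc1
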